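**Retrosynthetic overview**
- The strategy rests on ring A, the carbocycle C4a–C5–C6–C7–C8–C8a of the chromene. It is a cyclohexanetrione enol whose quaternary C6 lies between the enol carbon C5 and the ketone carbon C7, so C6 is made as an acyclic malonate carbon and ring A is closed beside it.
- Last bond: C4a–C5, by a vinylogous Dieckmann closure of an open-chain pyranone keto ester in which the ring oxygen already sits on the future C8a.
- The pyranone (O1–C2 bond) comes from oxa-Michael closure of a triketo acid. The triketo acid comes from C-acylation (C7–C8 bond) of the polyanion of a glutarate-derived diketo acid with a malonyl half-ester chloride.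
- The quaternary carbon is set by asymmetric phase-transfer prenylation of a cyclobutylmethyl malonate. The cyclobutane is made by a 4-exo epoxynitrile cyclisation of a kinetically resolved epoxide. The side-chain centre comes from desymmetrised 3-propylglutaric anhydride.
- Ring order: cyclobutane, then dihydropyranone, then ring A.

Key step: step 18

Assumption: the facial sense of the cinchonidinium-catalysed prenylation (step 10) and the carbonyl chosen by quinidine in the anhydride opening (step 13) are taken as drawn; if either proves opposite, the pseudoenantiomeric alkaloid (cinchoninium salt, quinine) is used. β-Dicarbonyl compounds are drawn as one tautomer.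

**Route**

Step 1
Reactants: 1 2,2-dimethylpent-4-enal
Product: 2 3,3-dimethylhex-5-enenitrile
Conditions: TosMIC, KOtBu, DME, −50 → −20 °C; then MeOH, reflux
Reagents that add atoms: p-toluenesulfonylmethyl isocyanide (TosMIC), Cc1ccc(cc1)S(=O)(=O)C[N+]#[C-]
Why: The Van Leusen reductive cyanation should convert the non-enolisable neopentyl aldehyde into the nitrile with one more carbon, leaving the terminal alkene untouched.

Step 2
Reactants: 2 3,3-dimethylhex-5-enenitrile
Product: 3 rac-3,3-dimethyl-4-(oxiran-2-yl)butanenitrile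
Conditions: mCPBA, CH2Cl2, 0 °C → rt
Reagents that add atoms: 3-chloroperbenzoic acid, OOC(=O)c1cccc(Cl)c1
Why: Prilezhaev epoxidation takes place at the only alkene, the nitrile being inert to the peracid.

Step 3
Reactants: 3 rac-3,3-dimethyl-4-(oxiran-2-yl)butanenitrile
Product: 4 3,3-dimethyl-4-[(2R)-oxiran-2-yl]butanenitrile
Conditions: (R,R)-(salen)Co(OAc) (trivalent cobalt; salen = N,N′-bis(3,5-di-tert-butylsalicylidene)-(1R,2R)-cyclohexane-1,2-diamine), 0.5 mol%, H2O (0.55 equiv), THF, 0 °C → rt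
Reagents that add atoms: none
Why: In the hydrolytic kinetic resolution the (R,R)-catalyst should hydrate the (S)-epoxide much faster, so the (R)-epoxide is recovered and carries the configuration that becomes, after inversion in step 4, the ring carbon bearing the CH2O group.

Step 4
Reactants: 4 3,3-dimethyl-4-[(2R)-oxiran-2-yl]butanenitrile
Product: 6 (4R)-4-({[tert-butyl(dimethyl)silyl]oxy}methyl)-2,2-dimethylcyclobutane-1-carbonitrile (C-1 epimers), via hydroxy nitrile 5 (not isolated)
Conditions: LiN(SiMe3)2 (1.1 equiv), toluene, 0 °C → rt; then TBSCl, DMAP (cat.), THF, rt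
Reagents that add atoms: tert-butyldimethylsilyl chloride, CC(C)(C)[Si](C)(C)Cl
Why: In this epoxynitrile cyclisation the nitrile-stabilised carbanion should open the epoxide at its internal carbon in the 4-exo-tet mode (collinear attack, favoured over 5-endo and helped by the gem-dimethyl group) with inversion, which sets C-4 as (R), while C-1 forms as a mixture that step 5 corrects and the lithium alkoxide is silylated in the same flask.

Step 5
Reactants: 6 (4R)-4-({[tert-butyl(dimethyl)silyl]oxy}methyl)-2,2-dimethylcyclobutane-1-carbonitrile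
Product: 8 1-[(1S,4R)-4-({[tert-butyl(dimethyl)silyl]oxy}methyl)-2,2-dimethylcyclobutyl]ethan-1-one (trans), via ketimine 7 (not isolated)
Conditions: MeLi, Et2O, 0 °C → rt; 1 M HCl, THF, 0 °C; then K2CO3, MeOH, rt
Reagents that add atoms: methyllithium, [Li]C; water, O
Why: Addition of MeLi to the nitrile and hydrolysis of the ketimine should give the methyl ketone, and base-mediated enolisation then equilibrates C-1 to the more stable trans-1,2-disubstituted cyclobutane, so this stereocentre is set under thermodynamic control.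

Step 6
Reactants: 8 1-[(1S,4R)-4-({[tert-butyl(dimethyl)silyl]oxy}methyl)-2,2-dimethylcyclobutyl]ethan-1-one
Product: 9 tert-butyl{[(1R,2R)-3,3-dimethyl-2-(prop-1-en-2-yl)cyclobutyl]methoxy}dimethylsilane
Conditions: Ph3PCH3Br, KOtBu, THF, 0 °C → rt
Reagents that add atoms: methyltriphenylphosphonium bromide, C[P+](c1ccccc1)(c1ccccc1)c1ccccc1.[Br-]
Why: Wittig methylenation of the methyl ketone builds the isopropenyl group, and any epimerisation by the basic ylide only returns the favoured trans isomer.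

Step 7
Reactants: 9 tert-butyl{[(1R,2R)-3,3-dimethyl-2-(prop-1-en-2-yl)cyclobutyl]methoxy}dimethylsilane
Product: 10 [(1R,2R)-3,3-dimethyl-2-(prop-1-en-2-yl)cyclobutyl]methanol
Conditions: Bu4NF, THF, 0 °C → rt
Reagents that add atoms: none
Why: Fluoride-induced desilylation frees the primary alcohol without touching the alkene or the ring stereocentres.

Step 8
Reactants: 10 [(1R,2R)-3,3-dimethyl-2-(prop-1-en-2-yl)cyclobutyl]methanol
Product: 11 (1R,2R)-1-(iodomethyl)-3,3-dimethyl-2-(prop-1-en-2-yl)cyclobutane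
Conditions: I2, PPh3, imidazole, CH2Cl2, 0 °C → rt
Reagents that add atoms: iodine, II
Why: Appel-type iodination proceeds by SN2 displacement of an oxyphosphonium group at the primary carbon, so no cation forms next to the cyclobutane.

Step 9
Reactants: 11 (1R,2R)-1-(iodomethyl)-3,3-dimethyl-2-(prop-1-en-2-yl)cyclobutane; 12 tert-butyl methyl propanedioate (2 equiv)
Product: 13 1-tert-butyl 3-methyl 2-{[(1R,2R)-3,3-dimethyl-2-(prop-1-en-2-yl)cyclobutyl]methyl}propanedioate (C-2 epimers)
Conditions: NaH, DMF, 0 °C; then 11, 60 °C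
Reagents that add atoms: none
Why: Malonic ester alkylation, an SN2 reaction of the sodium malonate with the primary iodide in which the excess of 12 suppresses double alkylation; the malonate carbon stays enolisable, so its configuration is of no consequence.

Step 10
Reactants: 13 1-tert-butyl 3-methyl 2-{[(1R,2R)-3,3-dimethyl-2-(prop-1-en-2-yl)cyclobutyl]methyl}propanedioate; 14 1-bromo-3-methylbut-2-ene (prenyl bromide)
Product: 15 1-tert-butyl 3-methyl (2R)-2-{[(1S,2R)-3,3-dimethyl-2-(prop-1-en-2-yl)cyclobutyl]methyl}-2-(3-methylbut-2-en-1-yl)propanedioate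
Conditions: N-(9-anthracenylmethyl)cinchonidinium chloride (10 mol%), 50% aq. KOH, toluene, −20 °C
Reagents that add atoms: none
Why: In this asymmetric phase-transfer alkylation the chiral cinchonidinium cation forms a tight ion pair with the malonate enolate, whose faces differ through the methyl and tert-butyl ester groups, and directs prenyl bromide to one face, so the quaternary carbon is set under catalyst control.

Step 11
Reactants: 15 1-tert-butyl 3-methyl (2R)-2-{[(1S,2R)-3,3-dimethyl-2-(prop-1-en-2-yl)cyclobutyl]methyl}-2-(3-methylbut-2-en-1-yl)propanedioate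
Product: 17 (2S)-2-{[(1S,2R)-3,3-dimethyl-2-(prop-1-en-2-yl)cyclobutyl]methyl}-2-(methoxycarbonyl)-5-methylhex-4-enoic acid, via trimethylsilyl ester 16 (not isolated)
Conditions: TMSOTf, 2,6-lutidine, CH2Cl2, 0 °C → rt; then H2O
Reagents that add atoms: none
Why: Silyl triflate-mediated cleavage of the tert-butyl ester (O-silylation, loss of 2-methylpropene) runs under buffered aprotic conditions that should spare the methyl ester and both alkenes, and the silyl ester is hydrolysed on work-up.

Step 12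
Reactants: 17 (2S)-2-{[(1S,2R)-3,3-dimethyl-2-(prop-1-en-2-yl)cyclobutyl]methyl}-2-(methoxycarbonyl)-5-methylhex-4-enoic acid
Product: 18 methyl (2R)-2-(chlorocarbonyl)-2-{[(1S,2R)-3,3-dimethyl-2-(prop-1-en-2-yl)cyclobutyl]methyl}-5-methylhex-4-enoate
Conditions: 1-chloro-N,N,2-trimethylprop-1-en-1-amine, CH2Cl2, 0 °C → rt
Reagents that add atoms: 1-chloro-N,N,2-trimethylprop-1-en-1-amine, CC(C)=C(Cl)N(C)C
Why: The α-chloroenamine converts the hindered acid into the acid chloride under neutral conditions (no HCl to add to the alkenes), and the quaternary α-carbon rules out ketene formation or epimerisation.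

Step 13
Reactants: 19 3-propylglutaric anhydride
Product: 20 (3S)-3-(2-methoxy-2-oxoethyl)hexanoic acid
Conditions: quinidine (1.1 equiv), MeOH (3 equiv), toluene, −55 °C
Reagents that add atoms: methanol, CO
Why: Alkaloid-mediated desymmetrising methanolysis of the prochiral anhydride, in which quinidine-bound methanol opens one of the two enantiotopic carbonyl groups and thereby sets the C-3 stereocentre.

Step 14
Reactants: 20 (3S)-3-(2-methoxy-2-oxoethyl)hexanoic acid; 21 mesityl oxide (4-methylpent-3-en-2-one)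
Product: 23 methyl (3S)-9-methyl-5,7-dioxo-3-propyldec-8-enoate, via acyl imidazolide 22 (not isolated)
Conditions: 20, CDI, THF, rt; 21, LiN(iPr)2 (2.3 equiv each), THF, −78 °C; combine, −78 → −40 °C; AcOH
Reagents that add atoms: none
Why: Crossed Claisen condensation in which the kinetic C-1 lithium enolate of 21 is C-acylated by the acyl imidazolide, a far better acyl donor than the methyl ester, the second equivalent of enolate taking the acidic proton of the β-diketone formed.

Step 15
Reactants: 23 methyl (3S)-9-methyl-5,7-dioxo-3-propyldec-8-enoate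
Product: 24 (3S)-9-methyl-5,7-dioxo-3-propyldec-8-enoic acid
Conditions: LiOH, THF/H2O, 0 °C → rt; then 1 M HCl
Reagents that add atoms: lithium hydroxide, [Li+].[OH-]
Why: Saponification of the unhindered methyl ester, with the β-diketone shielded as its enolate, frees the carboxyl group so that no ester α-protons compete in step 16 and no deprotection is needed after the key step.

Step 16
Reactants: 18 methyl (2R)-2-(chlorocarbonyl)-2-{[(1S,2R)-3,3-dimethyl-2-(prop-1-en-2-yl)cyclobutyl]methyl}-5-methylhex-4-enoate; 24 (3S)-9-methyl-5,7-dioxo-3-propyldec-8-enoic acid (2 equiv)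
Product: 25 (3R)-4-[(2S)-2-{[(1S,2R)-3,3-dimethyl-2-(prop-1-en-2-yl)cyclobutyl]methyl}-2-(methoxycarbonyl)-5-methylhex-4-enoyl]-9-methyl-5,7-dioxo-3-propyldec-8-enoic acid (C-4 epimers)
Conditions: 24, LiN(iPr)2 (6.2 equiv), THF, −78 → 0 °C; then 18, −78 °C; AcOH, −78 °C
Reagents that add atoms: none
Why: γ-Acylation of a β-diketone polyanion, in which the base removes in turn the carboxylic acid proton, the C-6 proton between the two ketones and a C-4 proton (the only sp3 α′ position; α-deprotonation of the carboxylate is much slower), and the most basic C-4 carbanion is C-acylated by the acid chloride at −78 °C, the cold quench keeping the product polyanion from cyclising, while the new C-4 centre stays enolisable and is of no consequence.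

Step 17
Reactants: 25 (3R)-4-[(2S)-2-{[(1S,2R)-3,3-dimethyl-2-(prop-1-en-2-yl)cyclobutyl]methyl}-2-(methoxycarbonyl)-5-methylhex-4-enoyl]-9-methyl-5,7-dioxo-3-propyldec-8-enoic acid
Product: 26 (3R)-3-[(3S)-3-{[(1S,2R)-3,3-dimethyl-2-(prop-1-en-2-yl)cyclobutyl]methyl}-1-(6,6-dimethyl-4-oxo-5,6-dihydro-4H-pyran-2-yl)-3-(methoxycarbonyl)-6-methyl-2-oxohept-5-en-1-yl]hexanoic acid (C-1′ epimers)
Conditions: camphor-10-sulfonic acid (0.2 equiv), CH2Cl2, rt
Reagents that add atoms: none
Why: Acid-catalysed intramolecular oxa-Michael addition (6-endo-trig) of the C-5 enol oxygen to the activated isobutenyl ketone should close the 2,2-dimethyl-2,3-dihydropyran-4-one, since the other ketone oxygen could only form an eight-membered ring, the crowded C-1′ ketone enolises poorly toward 4-pyranone formation, and the weak sulfonic acid does not protonate the alkenes.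

Step 18
Reactants: 26 (3R)-3-[(3S)-3-{[(1S,2R)-3,3-dimethyl-2-(prop-1-en-2-yl)cyclobutyl]methyl}-1-(6,6-dimethyl-4-oxo-5,6-dihydro-4H-pyran-2-yl)-3-(methoxycarbonyl)-6-methyl-2-oxohept-5-en-1-yl]hexanoic acid
Product: 27 (3R)-3-[(6R)-6-{[(1S,2R)-3,3-dimethyl-2-(prop-1-en-2-yl)cyclobutyl]methyl}-5-hydroxy-2,2-dimethyl-6-(3-methylbut-2-en-1-yl)-4,7-dioxo-3,4,6,7-tetrahydro-2H-chromen-8-yl]hexanoic acid (CNP0358381.1)
Conditions: KOtBu (2.2 equiv), THF, 0 °C → rt; then 1 M HCl, 0 °C
Reagents that add atoms: none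
Why: KOtBu removes the carboxylic acid proton and the C-1′ proton between the C-2′ ketone and the pyranone, giving an extended enolate that is nucleophilic at the pyranone α-carbon (C-3 of the pyranyl ring); this carbon attacks the methyl ester on the quaternary carbon, methoxide leaves, the very acidic ring C–H is deprotonated to the triketone enolate, and acidification should give 27. The closest known reaction type is the Dieckmann (intramolecular Claisen) condensation that gives 2-acylcyclohexane-1,3,5-triones, here run through the dienolate of a vinylogous ester. Ring A closes in the 6-(enolexo)-exo-trig mode. No stereocentre is formed and the four present are safe, since the quaternary carbon and the side-chain CH carry no acidic proton and the cyclobutane is remote. The step needs C-acylation through the pyranone α-carbon only, which the substrate secures because C-1′ would close a four-membered ring and the enolate oxygens four- or eight-membered rings, while the ring oxygen already sits on the future C-8a so that only one chromanone can result. Limiting the base to 2.2 equiv leaves the pyranone C-5 methylene protonated, so the ring is not opened by β-elimination.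

**Compound list**

1 | 2,2-dimethylpent-4-enal | C=CCC(C)(C)C=O | starting material
2 | 3,3-dimethylhex-5-enenitrile | C=CCC(C)(C)CC#N | intermediate
3 | rac-3,3-dimethyl-4-(oxiran-2-yl)butanenitrile | N#CCC(C)(C)CC1CO1 | intermediate
4 | 3,3-dimethyl-4-[(2R)-oxiran-2-yl]butanenitrile | N#CCC(C)(C)C[C@@H]1CO1 | intermediate
5 | (4R)-4-(hydroxymethyl)-2,2-dimethylcyclobutane-1-carbonitrile (lithium alkoxide in the flask, C-1 epimers) | N#CC1[C@H](CO)CC1(C)C | intermediate
6 | (4R)-4-({[tert-butyl(dimethyl)silyl]oxy}methyl)-2,2-dimethylcyclobutane-1-carbonitrile (C-1 epimers) | N#CC1[C@H](CO[Si](C)(C)C(C)(C)C)CC1(C)C | intermediate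
7 | 1-[(4R)-4-({[tert-butyl(dimethyl)silyl]oxy}methyl)-2,2-dimethylcyclobutyl]ethan-1-imine (C-1 epimers) | CC(=N)C1[C@H](CO[Si](C)(C)C(C)(C)C)CC1(C)C | intermediate
8 | 1-[(1S,4R)-4-({[tert-butyl(dimethyl)silyl]oxy}methyl)-2,2-dimethylcyclobutyl]ethan-1-one | CC(=O)[C@H]1[C@H](CO[Si](C)(C)C(C)(C)C)CC1(C)C | intermediate
9 | tert-butyl{[(1R,2R)-3,3-dimethyl-2-(prop-1-en-2-yl)cyclobutyl]methoxy}dimethylsilane | C=C(C)[C@H]1[C@H](CO[Si](C)(C)C(C)(C)C)CC1(C)C | intermediate
10 | [(1R,2R)-3,3-dimethyl-2-(prop-1-en-2-yl)cyclobutyl]methanol | C=C(C)[C@H]1[C@H](CO)CC1(C)C | intermediate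
11 | (1R,2R)-1-(iodomethyl)-3,3-dimethyl-2-(prop-1-en-2-yl)cyclobutane | C=C(C)[C@H]1[C@H](CI)CC1(C)C | intermediate
12 | tert-butyl methyl propanedioate | COC(=O)CC(=O)OC(C)(C)C | starting material
13 | 1-tert-butyl 3-methyl 2-{[(1R,2R)-3,3-dimethyl-2-(prop-1-en-2-yl)cyclobutyl]methyl}propanedioate (C-2 epimers) | C=C(C)[C@H]1[C@H](CC(C(=O)OC)C(=O)OC(C)(C)C)CC1(C)C | intermediate
14 | 1-bromo-3-methylbut-2-ene (prenyl bromide) | CC(C)=CCBr | starting material
15 | 1-tert-butyl 3-methyl (2R)-2-{[(1S,2R)-3,3-dimethyl-2-(prop-1-en-2-yl)cyclobutyl]methyl}-2-(3-methylbut-2-en-1-yl)propanedioate | C=C(C)[C@H]1[C@H](C[C@@](CC=C(C)C)(C(=O)OC)C(=O)OC(C)(C)C)CC1(C)C | intermediate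
16 | 1-methyl 3-trimethylsilyl (2R)-2-{[(1S,2R)-3,3-dimethyl-2-(prop-1-en-2-yl)cyclobutyl]methyl}-2-(3-methylbut-2-en-1-yl)propanedioate | C=C(C)[C@H]1[C@H](C[C@@](CC=C(C)C)(C(=O)OC)C(=O)O[Si](C)(C)C)CC1(C)C | intermediate
17 | (2S)-2-{[(1S,2R)-3,3-dimethyl-2-(prop-1-en-2-yl)cyclobutyl]methyl}-2-(methoxycarbonyl)-5-methylhex-4-enoic acid | C=C(C)[C@H]1[C@H](C[C@@](CC=C(C)C)(C(=O)OC)C(=O)O)CC1(C)C | intermediate
18 | methyl (2R)-2-(chlorocarbonyl)-2-{[(1S,2R)-3,3-dimethyl-2-(prop-1-en-2-yl)cyclobutyl]methyl}-5-methylhex-4-enoate | C=C(C)[C@H]1[C@H](C[C@@](CC=C(C)C)(C(=O)OC)C(=O)Cl)CC1(C)C | intermediate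
19 | 3-propylglutaric anhydride (4-propyloxane-2,6-dione) | CCCC1CC(=O)OC(=O)C1 | starting material
20 | (3S)-3-(2-methoxy-2-oxoethyl)hexanoic acid | OC(=O)C[C@H](CCC)CC(=O)OC | intermediate
21 | mesityl oxide (4-methylpent-3-en-2-one) | CC(=O)C=C(C)C | starting material
22 | methyl (3S)-3-[2-(1H-imidazol-1-yl)-2-oxoethyl]hexanoate | COC(=O)C[C@@H](CCC)CC(=O)n1ccnc1 | intermediate
23 | methyl (3S)-9-methyl-5,7-dioxo-3-propyldec-8-enoate | COC(=O)C[C@@H](CCC)CC(=O)CC(=O)C=C(C)C | intermediate
24 | (3S)-9-methyl-5,7-dioxo-3-propyldec-8-enoic acid | OC(=O)C[C@@H](CCC)CC(=O)CC(=O)C=C(C)C | intermediate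
25 | (3R)-4-[(2S)-2-{[(1S,2R)-3,3-dimethyl-2-(prop-1-en-2-yl)cyclobutyl]methyl}-2-(methoxycarbonyl)-5-methylhex-4-enoyl]-9-methyl-5,7-dioxo-3-propyldec-8-enoic acid (C-4 epimers) | C=C(C)[C@H]1[C@H](C[C@@](CC=C(C)C)(C(=O)OC)C(=O)C([C@H](CCC)CC(=O)O)C(=O)CC(=O)C=C(C)C)CC1(C)C | intermediate
26 | (3R)-3-[(3S)-3-{[(1S,2R)-3,3-dimethyl-2-(prop-1-en-2-yl)cyclobutyl]methyl}-1-(6,6-dimethyl-4-oxo-5,6-dihydro-4H-pyran-2-yl)-3-(methoxycarbonyl)-6-methyl-2-oxohept-5-en-1-yl]hexanoic acid (C-1′ epimers) | C=C(C)[C@H]1[C@H](C[C@@](CC=C(C)C)(C(=O)OC)C(=O)C([C@H](CCC)CC(=O)O)C2=CC(=O)CC(C)(C)O2)CC1(C)C | intermediate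
27 | (3R)-3-[(6R)-6-{[(1S,2R)-3,3-dimethyl-2-(prop-1-en-2-yl)cyclobutyl]methyl}-5-hydroxy-2,2-dimethyl-6-(3-methylbut-2-en-1-yl)-4,7-dioxo-3,4,6,7-tetrahydro-2H-chromen-8-yl]hexanoic acid | C=C(C)[C@H]1[C@H](C[C@]2(CC=C(C)C)C(=O)C([C@H](CCC)CC(=O)O)=C3OC(C)(C)CC(=O)C3=C2O)CC1(C)C | target

**Step count**
Total: 18 steps. Longest linear sequence: 15 steps (steps 1–12, then 16–18).

**Steps most likely to fail**

Step 16. The trilithium species may be deprotonated at the wrong carbon (next to the carboxylate or at a γ-methyl group). Bond formation between the two hindered centres may also be slow enough for the triketone polyanion to close ring A through C-6 before the pyranone exists. The fallback sets out from 18 and comes back at 25. Acid chloride 18 would be reduced with LiAlH(OtBu)3 (THF, −78 °C) to the aldehyde methyl (2S)-2-{[(1S,2R)-3,3-dimethyl-2-(prop-1-en-2-yl)cyclobutyl]methyl}-2-formyl-5-methylhex-4-enoate F1. Aldol addition of the same trilithium species of 24 to F1 at −78 °C is fast, and the alkoxide formed cannot undergo Claisen closure; it should give the hydroxy diketo acid (3R)-4-[(2S)-2-{[(1S,2R)-3,3-dimethyl-2-(prop-1-en-2-yl)cyclobutyl]methyl}-1-hydroxy-2-(methoxycarbonyl)-5-methylhex-4-en-1-yl]-9-methyl-5,7-dioxo-3-propyldec-8-enoic acid F2. Oxidation of the secondary alcohol with Dess–Martin periodinane (NaHCO3, CH2Cl2) would then give 25.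

Step 18. A C-5 enolate of the pyranone may expel the ring oxygen (retro-oxa-Michael opening), which would scramble the chromanone regiochemistry. Attack on the neopentyl ester may also be too slow to compete with cleavage of the β-keto ester by methoxide. The fallback sets out from 25 and comes back at 27. Treating 25 with KOtBu (3.3 equiv, THF) would let the diketone carbon C-6 close ring A on the methyl ester by an ordinary Dieckmann condensation. This should give the acyl trione (3R)-3-[(5R)-5-{[(1S,2R)-3,3-dimethyl-2-(prop-1-en-2-yl)cyclobutyl]methyl}-2,4-dihydroxy-3-(3-methylbut-2-enoyl)-5-(3-methylbut-2-en-1-yl)-6-oxocyclohexa-1,3-dien-1-yl]hexanoic acid F3. Base-mediated oxa-Michael closure (K2CO3, 2-butanone, 60 °C) would then form the dihydropyranone. Regiochemistry is no longer controlled on this path, so 27 would have to be separated by preparative HPLC from the regioisomer (3R)-3-[(8R)-8-{[(1S,2R)-3,3-dimethyl-2-(prop-1-en-2-yl)cyclobutyl]methyl}-5-hydroxy-2,2-dimethyl-8-(3-methylbut-2-en-1-yl)-4,7-dioxo-3,4,7,8-tetrahydro-2H-chromen-6-yl]hexanoic acid F4.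

Step 17. Ring closure of the crowded, α-branched triketo acid may be sluggish or unselective. Possible diversions are dehydrative closure to a 4-pyranone and lactonisation of the free acid onto an enol, and a stronger acid would protonate the alkenes. The fallback sets out from 18 and comes back at 26; it closes the pyranone on an unbranched triketone and adds the side chain last.
- 6-Methylhept-5-ene-2,4-dione F5 would be made from the lithium enolate of 21 and N-acetylimidazole.
- Its dilithium salt (LiN(iPr)2, 2 equiv, THF) would be acylated at the terminal methyl group by 18 at −78 °C to give methyl (2S)-2-{[(1S,2R)-3,3-dimethyl-2-(prop-1-en-2-yl)cyclobutyl]methyl}-9-methyl-2-(3-methylbut-2-en-1-yl)-3,5,7-trioxodec-8-enoate F6.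
- Camphor-10-sulfonic acid would close F6 to methyl (2S)-2-{[(1S,2R)-3,3-dimethyl-2-(prop-1-en-2-yl)cyclobutyl]methyl}-4-(6,6-dimethyl-4-oxo-5,6-dihydro-4H-pyran-2-yl)-2-(3-methylbut-2-en-1-yl)-3-oxobutanoate F7.
- The acidic CH2 of F7 would add to (E)-hex-2-enal under iminium catalysis with (S)-α,α-diphenylprolinol trimethylsilyl ether (PhCO2H cat., toluene). The catalyst shields one face of the enal, so the side-chain carbon should form in the (R) configuration, giving methyl (2S,5R)-2-{[(1S,2R)-3,3-dimethyl-2-(prop-1-en-2-yl)cyclobutyl]methyl}-4-(6,6-dimethyl-4-oxo-5,6-dihydro-4H-pyran-2-yl)-2-(3-methylbut-2-en-1-yl)-3-oxo-5-(2-oxoethyl)octanoate F8.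
- Pinnick oxidation (NaClO2, NaH2PO4, 2-methylbut-2-ene, tBuOH/H2O) would give 26.

**Further compounds**
F1 | step 16 | methyl (2S)-2-{[(1S,2R)-3,3-dimethyl-2-(prop-1-en-2-yl)cyclobutyl]methyl}-2-formyl-5-methylhex-4-enoate | C=C(C)[C@H]1[C@H](C[C@@](CC=C(C)C)(C(=O)OC)C=O)CC1(C)C
F2 | step 16 | (3R)-4-[(2S)-2-{[(1S,2R)-3,3-dimethyl-2-(prop-1-en-2-yl)cyclobutyl]methyl}-1-hydroxy-2-(methoxycarbonyl)-5-methylhex-4-en-1-yl]-9-methyl-5,7-dioxo-3-propyldec-8-enoic acid | C=C(C)[C@H]1[C@H](C[C@@](CC=C(C)C)(C(=O)OC)C(O)C([C@H](CCC)CC(=O)O)C(=O)CC(=O)C=C(C)C)CC1(C)C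
F3 | step 18 | (3R)-3-[(5R)-5-{[(1S,2R)-3,3-dimethyl-2-(prop-1-en-2-yl)cyclobutyl]methyl}-2,4-dihydroxy-3-(3-methylbut-2-enoyl)-5-(3-methylbut-2-en-1-yl)-6-oxocyclohexa-1,3-dien-1-yl]hexanoic acid | C=C(C)[C@H]1[C@H](C[C@]2(CC=C(C)C)C(=O)C([C@H](CCC)CC(=O)O)=C(O)C(C(=O)C=C(C)C)=C2O)CC1(C)C
F4 | step 18 | (3R)-3-[(8R)-8-{[(1S,2R)-3,3-dimethyl-2-(prop-1-en-2-yl)cyclobutyl]methyl}-5-hydroxy-2,2-dimethyl-8-(3-methylbut-2-en-1-yl)-4,7-dioxo-3,4,7,8-tetrahydro-2H-chromen-6-yl]hexanoic acid | C=C(C)[C@H]1[C@H](C[C@]2(CC=C(C)C)C(=O)C([C@H](CCC)CC(=O)O)=C(O)C3=C2OC(C)(C)CC3=O)CC1(C)C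
F5 | step 17 | 6-methylhept-5-ene-2,4-dione | CC(=O)CC(=O)C=C(C)C
F6 | step 17 | methyl (2S)-2-{[(1S,2R)-3,3-dimethyl-2-(prop-1-en-2-yl)cyclobutyl]methyl}-9-methyl-2-(3-methylbut-2-en-1-yl)-3,5,7-trioxodec-8-enoate | C=C(C)[C@H]1[C@H](C[C@@](CC=C(C)C)(C(=O)OC)C(=O)CC(=O)CC(=O)C=C(C)C)CC1(C)C
F7 | step 17 | methyl (2S)-2-{[(1S,2R)-3,3-dimethyl-2-(prop-1-en-2-yl)cyclobutyl]methyl}-4-(6,6-dimethyl-4-oxo-5,6-dihydro-4H-pyran-2-yl)-2-(3-methylbut-2-en-1-yl)-3-oxobutanoate | C=C(C)[C@H]1[C@H](C[C@@](CC=C(C)C)(C(=O)OC)C(=O)CC2=CC(=O)CC(C)(C)O2)CC1(C)C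
F8 | step 17 | methyl (2S,5R)-2-{[(1S,2R)-3,3-dimethyl-2-(prop-1-en-2-yl)cyclobutyl]methyl}-4-(6,6-dimethyl-4-oxo-5,6-dihydro-4H-pyran-2-yl)-2-(3-methylbut-2-en-1-yl)-3-oxo-5-(2-oxoethyl)octanoate | C=C(C)[C@H]1[C@H](C[C@@](CC=C(C)C)(C(=O)OC)C(=O)C([C@H](CCC)CC=O)C2=CC(=O)CC(C)(C)O2)CC1(C)C
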